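**Retrosynthetic overview**
1. Ring A is read as a [4+2] product. C2(OH)–C3(Cl)–C4(OMe)–C5(H) is the carbon chain of a 2-chloro-1,1,3-trioxygenated buta-1,3-diene. C1 (depside carbonyl) and C6 (propyl) are the two alkyne carbons of a hex-2-ynoate.
2. Last disconnection: the free acid and the ring B C2 phenol come from a tert-butyl ester and a MOM ether, which acid cleaves together.
3. Key disconnection: ring A bonds C1–C2 and C5–C6, by Diels–Alder cycloaromatisation of the chlorodiene on the ring B aryl hex-2-ynoate. The depside C–O bond is therefore made earlier, on a linear unhindered acid.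
4. Ring B is bought as olivetolic acid and only dressed (ester, 4-O-acyl, 2-O-MOM). The diene comes in two steps from methyl 2-chloroacetoacetate, which brings in the chlorine, so no arene is ever chlorinated.
5. Ring order: ring B is purchased, and ring A is formed last and is the only ring built. The target has no stereocentre.

Key step: step 6

Assumption: the double-bond geometries of 10, 11 and 12 are not controlled and need not be, because C1 and C2 of the diene both end as aromatic carbons; one isomer of each is drawn.

**Step 1**
Reactants: 1 olivetolic acid (2,4-dihydroxy-6-pentylbenzoic acid)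
Product: 2 tert-butyl 2,4-dihydroxy-6-pentylbenzoate
Conditions: Cl3CC(=NH)OtBu (2 equiv), CH2Cl2/THF, rt, 16 h
Reagents that add atoms: tert-butyl 2,2,2-trichloroacetimidate, CC(C)(C)OC(=N)C(Cl)(Cl)Cl
Why: Alkylative esterification with a trichloroacetimidate, in which only the carboxylic acid is acidic enough to protonate the imidate and then captures the tert-butyl cation on oxygen, so the crowded 2,6-disubstituted carbonyl carbon is never attacked, the phenols stay free and room temperature spares the decarboxylation-prone acid.

**Step 2**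
Reactants: 2 tert-butyl 2,4-dihydroxy-6-pentylbenzoate; 3 hex-2-ynoic acid
Product: 5 tert-butyl 4-(hex-2-ynoyloxy)-2-hydroxy-6-pentylbenzoate, via O-acylisourea 4 (not isolated)
Conditions: 3 (1.05 equiv), DCC (1.1 equiv), DMAP (0.05 equiv), CH2Cl2, 0 °C to rt
Reagents that add atoms: none
Why: Steglich esterification, the usual way to aryl alk-2-ynoates, in which the C2 hydroxyl is tied up in a hydrogen bond to the neighbouring ester carbonyl so that only the free C4 phenol is acylated, while low temperature and little DMAP hold back oxa-Michael addition to the ynoate.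

**Step 3**
Reactants: 5 tert-butyl 4-(hex-2-ynoyloxy)-2-hydroxy-6-pentylbenzoate
Product: 6 tert-butyl 4-(hex-2-ynoyloxy)-2-(methoxymethoxy)-6-pentylbenzoate
Conditions: MeOCH2Cl (3 equiv), iPr2NEt (4 equiv), CH2Cl2, 0 °C to 40 °C
Reagents that add atoms: chloromethyl methyl ether, COCCl
Why: Williamson-type O-alkylation of the phenol by the highly reactive α-chloro ether under a non-nucleophilic amine base that neither cleaves the aryl ester nor adds to the alkyne, which masks the only acidic proton that would otherwise protonate the ketene acetal in step 6.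

**Step 4**
Reactants: 7 methyl 2-chloroacetoacetate (racemic, configurationally labile); 8 trimethyl orthoformate
Product: 10 methyl (Z)-2-chloro-3-methoxybut-2-enoate, via dimethyl ketal 9 (not isolated)
Conditions: 8 (1.5 equiv), H2SO4 (cat.), neat, rt to 50 °C; then distillation under reduced pressure
Reagents that add atoms: trimethyl orthoformate 8, COC(OC)OC
Why: Acid-catalysed ketalisation by the orthoester followed by loss of methanol, as practised on the parent acetoacetate, with elimination towards the acidic C2–H giving the conjugated tetrasubstituted enol ether.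

**Step 5**
Reactants: 10 methyl (Z)-2-chloro-3-methoxybut-2-enoate
Product: 12 (1E)-2-chloro-1,3-dimethoxy-1-(trimethylsilyloxy)buta-1,3-diene, via lithium dienolate 11 (not isolated)
Conditions: LiN(iPr)2 (1.1 equiv), THF, −78 °C, 1 h; Me3SiCl (1.3 equiv), −78 °C to rt; pentane, filtration, bulb-to-bulb distillation
Reagents that add atoms: chlorotrimethylsilane, C[Si](C)(C)Cl
Why: γ-Deprotonation and O-silylation, the standard preparation of vinylketene silyl acetals, which is unambiguous here because C2 carries no hydrogen and the C4 methyl is the only acidic site, and because α-chloro ester enolates persist at −78 °C.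

**Step 6**
Reactants: 6 tert-butyl 4-(hex-2-ynoyloxy)-2-(methoxymethoxy)-6-pentylbenzoate; 12 (1E)-2-chloro-1,3-dimethoxy-1-(trimethylsilyloxy)buta-1,3-diene
Product: 15 tert-butyl 4-[(3-chloro-2-hydroxy-4-methoxy-6-propylbenzoyl)oxy]-2-(methoxymethoxy)-6-pentylbenzoate, via cyclohexa-1,4-diene cycloadduct 13 (not isolated), via ring A trimethylsilyl ether 14 (not isolated)
Conditions: 12 (3 equiv, in portions), xylene (ca. 1 M), sealed tube, Ar, 130 °C, 24–72 h; then THF/10% aq. citric acid, rt
Reagents that add atoms: none
Why: This is a normal-electron-demand Diels–Alder reaction whose two bonds form unequally: the CH2 terminus of 12 has the largest HOMO coefficient, because the C3 methoxy group and both acetal oxygens donate towards it, so it attacks the propyl-bearing β carbon of the ynoate (ring A bond C5–C6), and the ketene-acetal carbon then closes on the α carbon (bond C1–C2). Six-membered ring A is closed by an intermolecular [4+2] cycloaddition as cyclohexa-1,4-diene 13, whose two sp3 carbons are the mixed acetal C2 and the methylene C5; 1,4-elimination of methanol across them gives silyl ether 14, any 13 that lasts until work-up collapses through the dienone to the same phenol, and citric acid cleaves the O–Si bond without touching the MOM ether or the tert-butyl ester. The closest known reaction type is the cycloaromatisation of 1-alkoxy-1-silyloxy-3-alkoxy- and 1,3-bis(silyloxy)buta-1,3-dienes with alk-2-ynoates, β-alkyl ones included, to 6-alkylresorcylates; chlorine on C2 of the diene lowers its HOMO and the β-propyl group shields the alkyne, so excess diene, high concentration and long heating are planned. No stereocentre remains, since the acetal carbon of 13 forms racemic and is flattened on aromatisation, as is the C1=C2 geometry of 12. The step needs regioselectivity (propyl next to C5–H, carbonyl next to C2–OH), which the matched polarity of the two unsymmetrical partners secures, and chemoselectivity, which holds because the ynoate is the only electron-poor π bond of 6, 6 has no acidic proton to destroy the ketene acetal, and the aryloxy group lowers the alkyne LUMO below that of an alkyl ester.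

**Step 7**
Reactants: 15 tert-butyl 4-[(3-chloro-2-hydroxy-4-methoxy-6-propylbenzoyl)oxy]-2-(methoxymethoxy)-6-pentylbenzoate
Product: 16 4-[(3-chloro-2-hydroxy-4-methoxy-6-propylbenzoyl)oxy]-2-hydroxy-6-pentylbenzoic acid (target)
Conditions: CF3CO2H/CH2Cl2 (1:4), 0 °C to rt, 1–2 h; cold evaporation, aqueous work-up
Reagents that add atoms: none
Why: Acidolysis, in which the tert-butyl ester cleaves by alkyl–oxygen fission and the MOM acetal through its oxocarbenium ion, while the depside ester, aryl chloride and aryl methyl ether are inert to the acid and the short cold contact limits protodecarboxylation of the salicylic acid.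

**Compound list**
1 | olivetolic acid | CCCCCc1cc(O)cc(O)c1C(=O)O | starting material
2 | tert-butyl 2,4-dihydroxy-6-pentylbenzoate | CCCCCc1cc(O)cc(O)c1C(=O)OC(C)(C)C | intermediate
3 | hex-2-ynoic acid | CCCC#CC(=O)O | starting material
4 | N,N'-dicyclohexyl-O-(hex-2-ynoyl)isourea (not isolated) | CCCC#CC(=O)OC(=NC1CCCCC1)NC1CCCCC1 | intermediate
5 | tert-butyl 4-(hex-2-ynoyloxy)-2-hydroxy-6-pentylbenzoate | CCCCCc1cc(OC(=O)C#CCCC)cc(O)c1C(=O)OC(C)(C)C | intermediate
6 | tert-butyl 4-(hex-2-ynoyloxy)-2-(methoxymethoxy)-6-pentylbenzoate | CCCCCc1cc(OC(=O)C#CCCC)cc(OCOC)c1C(=O)OC(C)(C)C | intermediate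
7 | methyl 2-chloroacetoacetate (racemic) | CC(=O)C(Cl)C(=O)OC | starting material
8 | trimethyl orthoformate | COC(OC)OC | starting material
9 | methyl 2-chloro-3,3-dimethoxybutanoate (racemic, not isolated) | CC(OC)(OC)C(Cl)C(=O)OC | intermediate
10 | methyl (Z)-2-chloro-3-methoxybut-2-enoate | C/C(OC)=C(/Cl)C(=O)OC | intermediate
11 | lithium 2-chloro-1,3-dimethoxybuta-1,3-dien-1-olate (O–Li cis to C3 as drawn, not isolated) | C=C(OC)/C(Cl)=C(/OC)[O-].[Li+] | intermediate
12 | (1E)-2-chloro-1,3-dimethoxy-1-(trimethylsilyloxy)buta-1,3-diene | C=C(OC)/C(Cl)=C(/OC)O[Si](C)(C)C | intermediate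
13 | tert-butyl 4-{[5-chloro-4,6-dimethoxy-2-propyl-6-(trimethylsilyloxy)cyclohexa-1,4-diene-1-carbonyl]oxy}-2-(methoxymethoxy)-6-pentylbenzoate (racemic acetal carbon, not isolated) | CCCCCc1cc(OC(=O)C2=C(CCC)CC(OC)=C(Cl)C2(OC)O[Si](C)(C)C)cc(OCOC)c1C(=O)OC(C)(C)C | intermediate
14 | tert-butyl 4-{[3-chloro-4-methoxy-6-propyl-2-(trimethylsilyloxy)benzoyl]oxy}-2-(methoxymethoxy)-6-pentylbenzoate (not isolated) | CCCCCc1cc(OC(=O)c2c(CCC)cc(OC)c(Cl)c2O[Si](C)(C)C)cc(OCOC)c1C(=O)OC(C)(C)C | intermediate
15 | tert-butyl 4-[(3-chloro-2-hydroxy-4-methoxy-6-propylbenzoyl)oxy]-2-(methoxymethoxy)-6-pentylbenzoate | CCCCCc1cc(OC(=O)c2c(CCC)cc(OC)c(Cl)c2O)cc(OCOC)c1C(=O)OC(C)(C)C | intermediate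
16 | 4-[(3-chloro-2-hydroxy-4-methoxy-6-propylbenzoyl)oxy]-2-hydroxy-6-pentylbenzoic acid | CCCCCc1cc(OC(=O)c2c(CCC)cc(OC)c(Cl)c2O)cc(O)c1C(=O)O | target

Total step count: 7
Longest linear sequence: 5 (steps 1, 2, 3, 6, 7); the diene branch (steps 4, 5) joins at step 6.

**Steps most likely to fail**

1. **Step 6.**
   - *What may go wrong:* the cycloaddition may be slower than the thermal decay of the diene (O-to-C silyl shift, protonolysis by liberated methanol, oligomerisation). The adduct may also expel silanol in place of methanol, which would leave C2 methylated.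
   - *Fallback:* the cycloaddition is given up, ring A is made by arene functionalisation, and the depside bond is formed last. It sets out from 2 and comes back to the route at 16.
   - Commercial 1,3-dimethoxy-5-propylbenzene is lithiated between its two methoxy groups (nBuLi, THF, 0 °C) and quenched with C2Cl6 to give 2-chloro-1,3-dimethoxy-5-propylbenzene F1.
   - The two free positions of F1 are equivalent, so Rieche formylation (Cl2CHOMe, TiCl4, CH2Cl2, 0 °C) can give only 3-chloro-2,4-dimethoxy-6-propylbenzaldehyde F2.
   - BCl3 (CH2Cl2, −78 to 0 °C) cleaves only the methyl ether that chelates to the aldehyde and gives 3-chloro-2-hydroxy-4-methoxy-6-propylbenzaldehyde F3.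
   - Pinnick oxidation (NaClO2, NaH2PO4, 2-methylbut-2-ene, tBuOH/H2O) gives 3-chloro-2-hydroxy-4-methoxy-6-propylbenzoic acid F4.
   - DCC in toluene joins F4 to the free C4 phenol of 2 to give tert-butyl 4-[(3-chloro-2-hydroxy-4-methoxy-6-propylbenzoyl)oxy]-2-hydroxy-6-pentylbenzoate F5. CF3CO2H in CH2Cl2 then frees the acid 16.

2. **Step 5.**
   - *What may go wrong:* the α-chloro dienolate may decay (loss of chloride, halophilic attack by the amide base), it may be silylated on carbon, or the diene may hydrolyse during isolation.
   - *Fallback:* the strong base and step 4 are both avoided by soft enolisation to a bis(silyloxy)diene, and the C4 methyl ether is installed after the ring is built. It sets out from 7 and comes back to the route at 15.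
   - Compound 7 with Me3SiOSO2CF3 (2.2 equiv) and Et3N in Et2O at 0 °C should give (1E)-2-chloro-1-methoxy-1,3-bis(trimethylsilyloxy)buta-1,3-diene F6 (geometry of no consequence).
   - F6 replaces 12 in the cycloaromatisation with 6. After the citric acid work-up this gives tert-butyl 4-[(3-chloro-2,4-dihydroxy-6-propylbenzoyl)oxy]-2-(methoxymethoxy)-6-pentylbenzoate F7.
   - A Mitsunobu reaction with methanol (PPh3, DIAD, THF, 0 °C to rt) alkylates the unchelated, more acidic C4 phenol of ring A under neutral conditions and gives 15.

3. **Step 3.**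
   - *What may go wrong:* alkylation of the chelated phenol may be slow. Forcing it may let phenoxide attack the activated aryl ynoate (transacylation or oxa-Michael addition).
   - *Fallback:* the order is reversed, so the MOM ether is set with a strong base before the ynoate is present. It sets out from 2 and comes back to the route at 6.
   - BnBr and K2CO3 in acetone alkylate only the free C4 phenol and give tert-butyl 4-(benzyloxy)-2-hydroxy-6-pentylbenzoate F8.
   - NaH and MeOCH2Cl in DMF at 0 °C give tert-butyl 4-(benzyloxy)-2-(methoxymethoxy)-6-pentylbenzoate F9.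
   - Hydrogenolysis (H2, Pd/C, EtOAc) gives tert-butyl 4-hydroxy-2-(methoxymethoxy)-6-pentylbenzoate F10.
   - Steglich esterification of F10 with 3 (DCC, DMAP cat., CH2Cl2, 0 °C) gives 6.

**Further compounds**
F1 | step 6 | 2-chloro-1,3-dimethoxy-5-propylbenzene | CCCc1cc(OC)c(Cl)c(OC)c1
F2 | step 6 | 3-chloro-2,4-dimethoxy-6-propylbenzaldehyde | CCCc1cc(OC)c(Cl)c(OC)c1C=O
F3 | step 6 | 3-chloro-2-hydroxy-4-methoxy-6-propylbenzaldehyde | CCCc1cc(OC)c(Cl)c(O)c1C=O
F4 | step 6 | 3-chloro-2-hydroxy-4-methoxy-6-propylbenzoic acid | CCCc1cc(OC)c(Cl)c(O)c1C(=O)O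
F5 | step 6 | tert-butyl 4-[(3-chloro-2-hydroxy-4-methoxy-6-propylbenzoyl)oxy]-2-hydroxy-6-pentylbenzoate | CCCCCc1cc(OC(=O)c2c(CCC)cc(OC)c(Cl)c2O)cc(O)c1C(=O)OC(C)(C)C
F6 | step 5 | (1E)-2-chloro-1-methoxy-1,3-bis(trimethylsilyloxy)buta-1,3-diene | C=C(O[Si](C)(C)C)/C(Cl)=C(/OC)O[Si](C)(C)C
F7 | step 5 | tert-butyl 4-[(3-chloro-2,4-dihydroxy-6-propylbenzoyl)oxy]-2-(methoxymethoxy)-6-pentylbenzoate | CCCCCc1cc(OC(=O)c2c(CCC)cc(O)c(Cl)c2O)cc(OCOC)c1C(=O)OC(C)(C)C
F8 | step 3 | tert-butyl 4-(benzyloxy)-2-hydroxy-6-pentylbenzoate | CCCCCc1cc(OCc2ccccc2)cc(O)c1C(=O)OC(C)(C)C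
F9 | step 3 | tert-butyl 4-(benzyloxy)-2-(methoxymethoxy)-6-pentylbenzoate | CCCCCc1cc(OCc2ccccc2)cc(OCOC)c1C(=O)OC(C)(C)C
F10 | step 3 | tert-butyl 4-hydroxy-2-(methoxymethoxy)-6-pentylbenzoate | CCCCCc1cc(O)cc(OCOC)c1C(=O)OC(C)(C)C
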